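# Grevirobstol B: proposal for a total synthesis by a twofold palladium/norbornene relay that stitches the C16 chain across a preformed diaryl ether

Atom labels used throughout:
- Ring A: A-C1 (OH), A-C3 (bridging O), A-C5 (chain).
- Ring B: B-C1 (bridging O), B-C2 (OH), B-C4 (OH), B-C6 (chain).
- Chain: C1′ (on B-C6) to C16′ (on A-C5).

## Analysis of the target

Grevirobstol B (9) is a 22-membered cyclophane in which ring A (a resorcinol) and ring B (a benzene-1,2,4-triol) are joined twice. One link is the diaryl ether oxygen and the other is an unbranched, unfunctionalised (CH2)16 chain. The macrocycle runs through three atoms of ring A (meta bridge), the oxygen, two atoms of ring B (ortho bridge) and sixteen methylenes. There is no stereocentre and no double bond, and a loop of this size lets the rings turn freely, so nothing stereochemical has to be set. The sensitive part is the electron-rich triphenol, above all ring B, so the three OH groups stay masked as methyl ethers until the last step. The difficulty is positional and steric: B-C1 is flanked by the B-C2 oxygen and the B-C6 chain on a donor-rich ring, so a late C–O coupling is slow and no SNAr activation can be placed, while the chain offers no group at which a closure would leave no scar. The feature that the plan exploits concerns both chain termini. They stand on carbons that are meta to the OH-bearing carbons of their ring (A-C5 to A-C1 and A-C3; B-C6 to B-C2 and B-C4), which electrophilic substitution never reaches. Each is nevertheless the direct neighbour of a naturally addressable carbon (A-C6, ortho to the A-C1 oxygen and para to the A-C3 oxygen; B-C5, ortho to the B-C4 oxygen and para to the B-C2 oxygen), and the other neighbour of that carbon already bears oxygen.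

## Retrosynthetic reasoning

**9 ⇒ 8.** Only the three O–CH3 bonds are added. The skeleton is untouched, and the oxidation-prone free phenols appear only at the very end.

**8 ⇒ 4 + 6 (by way of 7).** The two aryl–CH2 bonds A-C5–C16′ and B-C6–C1′ are cut together.
- *What the cut produces.* Each arene gets back a hydrogen at the chain carbon and an iodine on the neighbouring carbon (A-C6, B-C5). The forward reaction is a palladium relay over a strained bicyclic alkene. The metal enters at C–I, is carried to the adjacent C–H, forms the aryl–CH2 bond there, and leaves the iodine position as C–H.
- *Why these bonds.* They are the only C–C bonds of the macrocycle not buried in a row of equal methylenes, so the cut leaves no scar.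
- *What is gained.* The chain becomes the symmetrical diiodide 6, so its orientation does not matter. Ring B loses its second ortho substituent, so the ether problem shrinks to an ordinary one. All regiochemistry is reduced to where an iodine sits.
- *Why A-C6 and not A-C4.* Palladium on A-C4 would sit ortho to the ether oxygen and could close a dibenzofuran onto B-C6–H.
- *What the forward step must achieve.* Two C–H alkylations, each at the only free ortho position; two hydride terminations; and ring closure rather than chain growth.

**4 ⇒ 3.** The C–I bond at B-C5 is cut. B-C5 is the most nucleophilic carbon of the whole diaryl ether, so an electrophilic iodine source places the handle without a directing group.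

**3 ⇒ 1 + 2.** The ether bond B-C1–O is cut at a stage where B-C6 still carries hydrogen and the phenol 1 has no ortho substituent. An oxidative copper(II) coupling of phenol and boronic acid is required. It leaves the C–I bond of 1 intact, which copper(I) or palladium(0) etherifications would not.

**6 ⇒ 5.** Two C–I bonds are traced back to the two primary alcohols of the catalogue diol.

## Alternatives that were turned down

**Alternative 1:** (the textbook route) cut in the middle of the chain, C8′=C9′.
- *Forward step.* Ring-closing metathesis of the bis(non-8-enyl) diaryl ether A1 to the cycloalkene A2 (E/Z mixture), then hydrogenation to 8.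
- *Why turned down.* The cut solves only the easy part. An unstrained 22-membered ring closes by many methods, whereas A1 still holds the doubly flanked ether B-C1–O and both arms at the donor-meta positions A-C5 and B-C6.
- Each arm must come from a prefunctionalised arene; for ring B this is a 2,3,5-trioxygenated building block that is not a catalogue item.
- The ether must be made with the ortho arm in place, and a C=C bond is created only to be erased.
- The step count should come to about twice that of the route below.

**Alternative 2:** cut of the ether bond B-C1–O as the ring-closing bond.
- *Forward step.* Ullmann-type macro-etherification of the iodophenol A3 or, in the biomimetic limit, dehydrogenative phenol coupling of the C2-symmetric bis-resorcinol A4.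
- *Why A3 was turned down.* Its carbon–halogen bond lies between OMe and the chain on a ring with ortho and para donors, so activation at copper is slowed sterically and electronically, and this under high dilution. Four phenolic oxygens on two nearly identical rings must also be told apart by protecting groups, which costs the steps that the symmetry had saved.
- *Why A4 was turned down.* Nothing directs O-attack on the partner ring over C–C coupling at the ortho/para carbons that carry the spin or charge density. The 1,2,4-trioxygenated product ring is also oxidised more easily than A4, so overoxidation is built in.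
- The copper variant is kept only as a fallback.

**Alternative 3:** cut through ring A itself (A-C1–A-C2 and A-C3–A-C4).
- *Forward step.* An intramolecular Danheiser benzannulation of the aryl ynol ether/cyclobutenone A5. Thermal ring opening of the cyclobutenone end, [2+2] addition to the ynol ether end and an electrocyclic cascade would build ring A with exactly its 1,3,5-pattern, close the macrocycle, and never form an aryl–O bond.
- *Why turned down.* The precursor costs more than the step wins, because its two termini exclude each other in preparation.
- The ynol ether needs an organolithium elimination that a cyclobutenone does not survive.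
- The cyclobutenone needs a ketene cycloaddition that attacks the ynol ether first.
- A C18 chain must be built linearly on a trioxygenated arene, and protecting detours push the sequence well beyond ten steps.

Key step: step 4

Remark (assumption): the target SMILES holds no stereocentre and the 22-membered loop is too large for stable planar chirality, so the compound is treated as achiral and "single enantiomer" requires no action.

## Route

Step 1
Reactants: 1 4-iodo-3-methoxyphenol; 2 (2,4-dimethoxyphenyl)boronic acid
Product: 3 1-(4-iodo-3-methoxyphenoxy)-2,4-dimethoxybenzene
Conditions: Cu(OAc)2, pyridine, 4 Å MS, CH2Cl2, dry air, rt (2 in excess)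
Reagents that add atoms: none
Why: Chan–Evans–Lam coupling (transmetalation of 2 to copper, phenoxide binding, C–O reductive elimination from Cu(III)) at room temperature. The C–I bond of 1 is not touched under these conditions, which an Ullmann or Pd etherification could not guarantee, and B-C1 has only one ortho substituent at this stage.

Step 2
Reactants: 3 1-(4-iodo-3-methoxyphenoxy)-2,4-dimethoxybenzene
Product: 4 1-iodo-5-(4-iodo-3-methoxyphenoxy)-2,4-dimethoxybenzene
Conditions: NIS (1.0 equiv), MeCN, 0 °C to rt, dark
Reagents that add atoms: N-iodosuccinimide, O=C1CCC(=O)N1I
Why: Electrophilic aromatic iodination; B-C5 is para to the B-C2 methoxy group and ortho to the B-C4 methoxy group and is the most nucleophilic carbon of 3. B-C3 is shielded between two OMe groups, B-C6 is meta to both, and ring A has one strong donor only and is deactivated by its iodine.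

Step 3
Reactants: 5 hexadecane-1,16-diol
Product: 6 1,16-diiodohexadecane
Conditions: I2, PPh3, imidazole, CH2Cl2, 0 °C to rt
Reagents that add atoms: iodine, II
Why: Appel-type iodination; both primary alcohols are activated as alkoxyphosphonium salts and displaced by iodide (SN2). Iodide is chosen over bromide because the palladacycles of step 4 must capture the chain ends at millimolar concentration.

Step 4
Reactants: 4 1-iodo-5-(4-iodo-3-methoxyphenoxy)-2,4-dimethoxybenzene; 6 1,16-diiodohexadecane
Product: 8 tri-O-methylgrevirobstol B, via ω-iodoalkyl mono-stitched aryl iodide 7 (not isolated)
Conditions: Pd(OAc)2 (20 mol %), P(2-furyl)3 (45 mol %), 7-bromonorbornene (4 equiv), Cs2CO3 (8 equiv), 1,4-dioxane, 100 °C; 4, 6 (1.0 equiv) and i-PrOH (3 equiv) added together by syringe pump over 24 h, final 2 mM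
Reagents that add atoms: none
Why: Proposed new method: a twofold Catellani-type relay (Pd(0)/norbornene ortho C–H alkylation with ipso hydrogenolysis) is used as a stitching macrocyclisation; the closest known reaction type is the intermolecular ortho-alkylation/ipso-hydride reduction of ortho-substituted aryl iodides with primary alkyl iodides, which turns 2-iodoanisoles into meta-alkylanisoles. At each C–I bond Pd(0) adds oxidatively, the norbornene inserts, and carbonate-assisted palladation of the only free ortho C–H (A-C5, B-C6) gives a five-membered aryl–norbornyl palladacycle that has no anionic ligand to exchange with the reductant and can therefore wait for an alkyl iodide. SN2-type oxidative addition of a primary C–I end gives Pd(IV), C(sp2)–C(sp3) reductive elimination forms the aryl–CH2 bond, the now doubly ortho-flanked aryl group expels the norbornene by β-carbon elimination, and isopropoxide delivers hydride (β-hydride elimination to acetone), so that the former iodine position ends as C–H. The less hindered and less electron-rich ring A iodide should react first and give 7; the second cycle on ring B then closes the 22-membered ring end to end by attack of the palladacycle on the tethered primary iodide (formally exo-tet), and no stereocentre is formed. Site selectivity is secured by the substrate: in each ring one ortho position is blocked by OMe, so only one C–H can be palladated and no dialkylation is possible; both iodines lie remote from the other ring, so no dibenzofuran-type direct arylation can end the cycle; and no free OH is present, so no O-alkylation competes. Ring closure over chain growth is secured by the slow joint feed of 4, 6 and the reductant into an excess of catalyst, mediator and base, which keeps free alkyl iodide below the effective molarity of the closure and keeps hydride scarce while the palladacycles wait. B-C6–H lies next to the aryloxy group, the known weak point of this relay, hence a C7-substituted norbornene of the kind devised for 2,5-disubstituted aryl iodides.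

Step 5
Reactants: 8 tri-O-methylgrevirobstol B
Product: 9 grevirobstol B
Conditions: BBr3 (6 equiv), CH2Cl2, −78 °C to rt; then ice-water, under Ar
Reagents that add atoms: none
Why: Lewis-acid cleavage of aryl methyl ethers; BBr3 binds each OMe oxygen and bromide attacks the methyl carbon (SN2). The diaryl ether has no sp3 carbon on oxygen and the chain has no functional group, so only the three methyl groups leave; work-up under argon protects the electron-rich ring B.

## Compound list

1 | 4-iodo-3-methoxyphenol | COc1cc(O)ccc1I | starting material
2 | (2,4-dimethoxyphenyl)boronic acid | COc1ccc(B(O)O)c(OC)c1 | starting material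
3 | 1-(4-iodo-3-methoxyphenoxy)-2,4-dimethoxybenzene | COc1ccc(Oc2ccc(I)c(OC)c2)c(OC)c1 | intermediate
4 | 1-iodo-5-(4-iodo-3-methoxyphenoxy)-2,4-dimethoxybenzene (I on A-C6 and B-C5) | COc1cc(OC)c(Oc2ccc(I)c(OC)c2)cc1I | intermediate
5 | hexadecane-1,16-diol | OCCCCCCCCCCCCCCCCO | starting material
6 | 1,16-diiodohexadecane | ICCCCCCCCCCCCCCCCI | intermediate
7 | 1-iodo-5-[3-(16-iodohexadecyl)-5-methoxyphenoxy]-2,4-dimethoxybenzene (not isolated) | COc1cc(CCCCCCCCCCCCCCCCI)cc(Oc2cc(I)c(OC)cc2OC)c1 | intermediate
8 | tri-O-methylgrevirobstol B (macrocycle of 9 with OMe on A-C1, B-C2 and B-C4) | COc1cc2cc(c1)Oc1c(OC)cc(OC)cc1CCCCCCCCCCCCCCCC2 | intermediate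
9 | grevirobstol B | Oc1cc2cc(c1)Oc1c(O)cc(O)cc1CCCCCCCCCCCCCCCC2 | target

## Step count and least certain steps

Total step count: 5. Longest linear sequence: 4 (steps 1, 2, 4, 5); step 3 runs in parallel.

**Step 4 (key step, proposed new method).**
- *Most likely failure.* The ring B iodine is lost as hydrogen before the relay has taken place. Palladation of B-C6–H must occur next to the aryloxy group. If it is slower than reversal of the norbornene insertion, the aryl–palladium species is reduced by the alcohol and the handle is gone.
- *Second risk.* Chain growth instead of ring closure. The first alkylation is bimolecular and needs a finite concentration of 6, whereas the second needs that concentration to be small.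
- *Third risk.* Reduction of the ring-opened norbornyl–palladium species while a palladacycle waits for its partner.
- *Fallback (known chemistry).* The closing bond is changed from aryl–CH2 to aryl–O; the fallback sets out from 6 and returns at 8. An excess of 6 is coupled with 3,5-dimethoxyphenylmagnesium bromide under Li2CuCl4 catalysis to 1-(16-iodohexadecyl)-3,5-dimethoxybenzene F1. NBS in MeCN brominates the innate position (ortho to the chain, para to OMe) to 2-bromo-1-(16-iodohexadecyl)-3,5-dimethoxybenzene F2. Commercial 3-bromo-5-methoxyphenol is silylated (TBSCl, imidazole) to (3-bromo-5-methoxyphenoxy)(tert-butyl)dimethylsilane F3. The Grignard reagent of F3 is coupled (Li2CuCl4, THF, 0 °C) with the primary iodide of F2 to tert-butyl{3-[16-(2-bromo-3,5-dimethoxyphenyl)hexadecyl]-5-methoxyphenoxy}dimethylsilane F4. TBAF frees 3-[16-(2-bromo-3,5-dimethoxyphenyl)hexadecyl]-5-methoxyphenol F5. A ligand-assisted Ullmann etherification (CuI, picolinic acid, Cs2CO3, dioxane, 110 °C, high dilution) then closes the ring to 8.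

**Step 1.**
- *Most likely failure.* Protodeboronation and oxidative hydroxylation of the electron-rich, ortho-methoxy boronic acid 2 outrun its transfer to copper, so conversion of 1 stalls.
- *Fallback.* The mechanism changes from oxidative copper coupling to SNAr; the fallback sets out from 2 and returns at 3. Compound 2 is oxidised (H2O2, aq. NaOH, THF) to 2,4-dimethoxyphenol F6. SNAr on 4-fluoro-2-methoxy-1-nitrobenzene (K2CO3, DMF, 80 °C) gives 2,4-dimethoxy-1-(3-methoxy-4-nitrophenoxy)benzene F7. Hydrogenation (H2, Pd/C) gives 4-(2,4-dimethoxyphenoxy)-2-methoxyaniline F8. Diazotisation followed by KI (Sandmeyer-type iodination) gives 3.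

**Step 2.**
- *Most likely failure.* Loss of ring selectivity, namely a second iodination at A-C4 (para to the ring A methoxy group), or oxidation of the trialkoxy ring by the iodonium source.
- *Fallback.* Ring A is switched off electronically instead of relying on relative rates; the fallback sets out from 2 and returns at 4. It runs through F6 and F7 as above. NIS then iodinates F7, whose nitro-bearing ring cannot react, to 1-iodo-2,4-dimethoxy-5-(3-methoxy-4-nitrophenoxy)benzene F9. Fe/NH4Cl reduces the nitro group without touching the C–I bond to 4-(5-iodo-2,4-dimethoxyphenoxy)-2-methoxyaniline F10. Diazotisation and KI give 4.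

**Step 5.**
- *Most likely failure.* Incomplete cleavage at the hindered B-C2 methoxy group, and oxidative degradation of the free triphenol during the acidic aqueous work-up.
- *Fallback.* The cleavage changes from electrophilic to nucleophilic dealkylation; the fallback runs from 8 directly to 9. Sodium dodecanethiolate in NMP at 130 °C attacks the methyl carbons by SN2 without Lewis acid or HBr. Acidification under argon follows, and no new compound is made on the way.

## Further compounds

F1 | step 4 | 1-(16-iodohexadecyl)-3,5-dimethoxybenzene | COc1cc(CCCCCCCCCCCCCCCCI)cc(OC)c1
F2 | step 4 | 2-bromo-1-(16-iodohexadecyl)-3,5-dimethoxybenzene | COc1cc(OC)c(Br)c(CCCCCCCCCCCCCCCCI)c1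
F3 | step 4 | (3-bromo-5-methoxyphenoxy)(tert-butyl)dimethylsilane | COc1cc(Br)cc(O[Si](C)(C)C(C)(C)C)c1
F4 | step 4 | tert-butyl{3-[16-(2-bromo-3,5-dimethoxyphenyl)hexadecyl]-5-methoxyphenoxy}dimethylsilane | COc1cc(CCCCCCCCCCCCCCCCc2cc(OC)cc(OC)c2Br)cc(O[Si](C)(C)C(C)(C)C)c1
F5 | step 4 | 3-[16-(2-bromo-3,5-dimethoxyphenyl)hexadecyl]-5-methoxyphenol | COc1cc(O)cc(CCCCCCCCCCCCCCCCc2cc(OC)cc(OC)c2Br)c1
F6 | step 1 | 2,4-dimethoxyphenol | COc1ccc(O)c(OC)c1
F7 | step 1 | 2,4-dimethoxy-1-(3-methoxy-4-nitrophenoxy)benzene | COc1ccc(Oc2ccc([N+](=O)[O-])c(OC)c2)c(OC)c1
F8 | step 1 | 4-(2,4-dimethoxyphenoxy)-2-methoxyaniline | COc1ccc(Oc2ccc(N)c(OC)c2)c(OC)c1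
F9 | step 2 | 1-iodo-2,4-dimethoxy-5-(3-methoxy-4-nitrophenoxy)benzene | COc1cc(OC)c(Oc2ccc([N+](=O)[O-])c(OC)c2)cc1I
F10 | step 2 | 4-(5-iodo-2,4-dimethoxyphenoxy)-2-methoxyaniline | COc1cc(OC)c(Oc2ccc(N)c(OC)c2)cc1I
F0 | step 5 | none | none
A1 | alternative 1 | 1,5-dimethoxy-2-[3-methoxy-5-(non-8-en-1-yl)phenoxy]-3-(non-8-en-1-yl)benzene | C=CCCCCCCCc1cc(OC)cc(Oc2c(OC)cc(OC)cc2CCCCCCCC=C)c1
A2 | alternative 1 | 8′,9′-didehydro-tri-O-methylgrevirobstol B (E/Z mixture) | COc1cc2cc(c1)Oc1c(OC)cc(OC)cc1CCCCCCCC=CCCCCCCC2
A3 | alternative 2 | 3-[16-(2-iodo-3,5-dimethoxyphenyl)hexadecyl]-5-methoxyphenol | COc1cc(O)cc(CCCCCCCCCCCCCCCCc2cc(OC)cc(OC)c2I)c1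
A4 | alternative 2 | 5,5′-(hexadecane-1,16-diyl)bis(benzene-1,3-diol) | Oc1cc(O)cc(CCCCCCCCCCCCCCCCc2cc(O)cc(O)c2)c1
A5 | alternative 3 | 3-{16-[2-(ethynyloxy)-3,5-dimethoxyphenyl]hexadecyl}cyclobut-2-en-1-one | C#COc1c(OC)cc(OC)cc1CCCCCCCCCCCCCCCCC1=CC(=O)C1
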